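**Strategy**

The flavone is disconnected at C4–C4a of ring C. Ring A is carried as a penta-oxygenated aryl vinyl ether whose only CH carbon is the future C4a, flanked by C8a (bearing O1) and C5 (bearing OBn); an activated carboxyl tethered through O1–C2=C3 can therefore bond only there. One intramolecular Friedel–Crafts acylation thus closes the pyranone and completes the flavone skeleton with every oxygen substituent in place. Its precursor is the (E)-3-aryl-3-aryloxy-2-methoxyacrylic acid, CO2H cis to the ring A aryloxy group, with all four phenols as benzyl ethers so that a mild anhydride activation suffices and no free phenol or hot strong acid is involved.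

Key step: step 9

Remarks on the chemistry:
- Syringol, 4-O-methylgallic acid and methyl methoxyacetate are taken as commercial.
- The 5-oxygen is carried as a benzyl ether, installed in the flask that forms the aryl vinyl ether, and the ring is closed with trifluoroacetic anhydride. Aryl benzyl ethers are cleaved and C-transferred in P2O5/MeSO3H or polyphosphoric acid, and a free 5-OH would be acylated by the activated acid.
- The alkene geometry is set before the key step (chelation-controlled enol triflation, then substitution with retention) and is not left to equilibration in acid. The Z acid would present its acyl group to the activated C2'/C6' of ring B.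

**Route**

Step 1
Reactants: 1 syringol (2,6-dimethoxyphenol)
Product: 2 benzyl ether 2-(benzyloxy)-1,3-dimethoxybenzene
Conditions: BnBr (1.1 equiv), K2CO3, DMF, rt
Reagents that add atoms: benzyl bromide, BrCc1ccccc1
Why: Williamson ether synthesis; the phenoxide, although flanked by two methoxy groups, should be alkylated cleanly by a benzylic bromide in a dipolar aprotic solvent.

Step 2
Reactants: 2 benzyl ether 2-(benzyloxy)-1,3-dimethoxybenzene
Product: 3 dibromide 3-(benzyloxy)-1,5-dibromo-2,4-dimethoxybenzene
Conditions: NBS (2.05 equiv), MeCN, 0 °C to rt, dark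
Reagents that add atoms: N-bromosuccinimide, O=C1CCC(=O)N1Br
Why: Electrophilic aromatic bromination; each outer methoxy group directs ortho/para to C4 and C6 of the 1,2,3-trialkoxybenzene, whereas the twisted central benzyloxy group hardly activates C5, so the 4,6-dibromide should form as it does with 1,2,3-trimethoxybenzene.

Step 3
Reactants: 3 dibromide 3-(benzyloxy)-1,5-dibromo-2,4-dimethoxybenzene
Product: 5 symmetric diol 5-(benzyloxy)-4,6-dimethoxybenzene-1,3-diol, via bis(pinacol boronate) 4 (not isolated)
Conditions: B2pin2 (2.6 equiv), Pd(dppf)Cl2 (5 mol%), KOAc, 1,4-dioxane, 90 °C; filter and concentrate; then 30% aq. H2O2, NaOH, THF, 0 °C; Na2SO3, then dilute HCl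
Reagents that add atoms: hydrogen peroxide, OO (the two new oxygen atoms of 5); bis(pinacolato)diboron, CC1(C)OB(OC1(C)C)B1OC(C)(C)C(C)(C)O1 (the boryl groups of 4 only)
Why: Miyaura borylation of both aryl bromides followed by oxidation of the two C–B bonds to C–O bonds with alkaline peroxide, run cold and quenched reductively to spare the electron-rich resorcinol.

Step 4
Reactants: 6 4-O-methylgallic acid (3,5-dihydroxy-4-methoxybenzoic acid)
Product: 7 benzyl 3,5-bis(benzyloxy)-4-methoxybenzoate
Conditions: BnBr (3.5 equiv), K2CO3, DMF, 60 °C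
Reagents that add atoms: benzyl bromide, BrCc1ccccc1
Why: Williamson alkylation of both phenols together with O-alkylation of the carboxylate, which protects ring B and provides a non-enolisable ester in one operation.

Step 5
Reactants: 7 benzyl 3,5-bis(benzyloxy)-4-methoxybenzoate; 8 methyl methoxyacetate
Product: 9 methyl 3-[3,5-bis(benzyloxy)-4-methoxyphenyl]-2-methoxy-3-oxopropanoate (racemic at C2; this centre becomes sp2 in step 6)
Conditions: 8 (2.5 equiv), LiHMDS (2.6 equiv), THF, −78 °C; then 7, −78 to 0 °C; aq. NH4Cl
Reagents that add atoms: none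
Why: Crossed Claisen condensation of a preformed α-alkoxy ester lithium enolate with a non-enolisable benzoate, driven by loss of benzyloxide and by deprotonation of the β-keto ester with the excess enolate.

Step 6
Reactants: 9 methyl 3-[3,5-bis(benzyloxy)-4-methoxyphenyl]-2-methoxy-3-oxopropanoate
Product: 10 methyl (E)-3-[3,5-bis(benzyloxy)-4-methoxyphenyl]-2-methoxy-3-{[(trifluoromethyl)sulfonyl]oxy}prop-2-enoate
Conditions: Tf2O (1.5 equiv), sat. aq. LiOH, toluene, 5 °C
Reagents that add atoms: trifluoromethanesulfonic anhydride, O=S(=O)(OS(=O)(=O)C(F)(F)F)C(F)(F)F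
Why: Chelation-controlled enol triflation of a β-keto ester; the lithium enolate is held as a six-membered chelate between the enolate oxygen and the ester carbonyl, so O-sulfonylation should place OTf cis to CO2Me, which is the E isomer here.

Step 7
Reactants: 10 methyl (E)-3-[3,5-bis(benzyloxy)-4-methoxyphenyl]-2-methoxy-3-{[(trifluoromethyl)sulfonyl]oxy}prop-2-enoate; 5 symmetric diol 5-(benzyloxy)-4,6-dimethoxybenzene-1,3-diol
Product: 12 methyl (E)-3-[3,5-bis(benzyloxy)-2,4-dimethoxyphenoxy]-3-[3,5-bis(benzyloxy)-4-methoxyphenyl]-2-methoxyprop-2-enoate, via phenol ester 11 (not isolated)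
Conditions: 5 (2.5 equiv), Cs2CO3 (1.2 equiv), degassed DMF, 0 °C to rt; then BnBr (6 equiv), Cs2CO3 (5 equiv), 40 °C
Reagents that add atoms: benzyl bromide, BrCc1ccccc1
Why: Vinylic nucleophilic substitution by addition–elimination at C3 of the β-triflyloxy enoate, followed in the same flask by Williamson benzylation of the remaining phenol; triflate should leave the ester-stabilised carbanion faster than the C2–C3 bond rotates, so the aryloxy group replaces OTf with retention, the excess of symmetric diol keeps double vinylation low, and the surplus diol is benzylated as well and removed on silica.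

Step 8
Reactants: 12 methyl (E)-3-[3,5-bis(benzyloxy)-2,4-dimethoxyphenoxy]-3-[3,5-bis(benzyloxy)-4-methoxyphenyl]-2-methoxyprop-2-enoate
Product: 13 (E)-3-[3,5-bis(benzyloxy)-2,4-dimethoxyphenoxy]-3-[3,5-bis(benzyloxy)-4-methoxyphenyl]-2-methoxyprop-2-enoic acid
Conditions: LiOH·H2O (6 equiv), THF/MeOH/H2O (3:1:1), 45 °C; then 1 M HCl, 0 °C, to pH 3
Reagents that add atoms: lithium hydroxide, [Li+].[OH-]
Why: Saponification of the methyl ester by acyl–oxygen cleavage; the carboxylate formed is a poor Michael acceptor, so the aryl vinyl ether and the alkene geometry should survive, and brief cold acidification liberates the acid.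

Step 9
Reactants: 13 (E)-3-[3,5-bis(benzyloxy)-2,4-dimethoxyphenoxy]-3-[3,5-bis(benzyloxy)-4-methoxyphenyl]-2-methoxyprop-2-enoic acid
Product: 15 chromone 5,7-bis(benzyloxy)-2-[3,5-bis(benzyloxy)-4-methoxyphenyl]-3,6,8-trimethoxy-4H-chromen-4-one, via acyl trifluoroacetate 14 (not isolated)
Conditions: TFAA (3 equiv), CH2Cl2 (0.02 M), 0 °C to rt; aq. NaHCO3
Reagents that add atoms: trifluoroacetic anhydride, O=C(OC(=O)C(F)(F)F)C(F)(F)F (the trifluoroacetyl group of 14 only; no atom of it remains in 15)
Why: Trifluoroacetic anhydride converts the acid into the mixed anhydride 14, whose acyl carbon (free or as the push–pull-stabilised acylium ion) is attacked by the only CH carbon of ring A, the future C4a, and the arenium ion then loses its proton to give the 4-pyranone and trifluoroacetic acid. The closest known reaction type is the intramolecular Friedel–Crafts acylation of β-aryloxyacrylic acids to chromones (Ruhemann- and Simonis-type closures) and of 2-aryloxybenzoic acids to xanthones, which runs with trifluoroacetic anhydride alone when the arene is alkoxy-rich. Ring C closes as a six-membered ring by 6-exo-trig attack of the arene on the activated carbonyl, which forms C4–C4a. No stereocentre is formed. The step needs regioselectivity within ring A and chemoselectivity against ring B: the first is secured because C4a is the single unsubstituted carbon of ring A, ortho to the 5-benzyloxy group and to O1, and the second because the E geometry holds the acyl group cis to the aryloxy oxygen and out of reach of C2'/C6' of ring B. The anhydride activation is mild enough that it should neither equilibrate that geometry nor cleave benzyl ethers.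

Step 10
Reactants: 15 chromone 5,7-bis(benzyloxy)-2-[3,5-bis(benzyloxy)-4-methoxyphenyl]-3,6,8-trimethoxy-4H-chromen-4-one
Product: 16 5,7,3',5'-tetrahydroxy-3,6,8,4'-tetramethoxyflavone (5,7-dihydroxy-2-(3,5-dihydroxy-4-methoxyphenyl)-3,6,8-trimethoxy-4H-chromen-4-one)
Conditions: H2 (1 atm), Pd/C (10 wt% palladium on carbon), THF/MeOH (1:1), rt
Reagents that add atoms: none
Why: Catalytic hydrogenolysis of the four aryl benzyl ethers; the aryl methyl ethers and the chromone C2=C3 bond should not be touched under these mild conditions, and the target has no stereocentre.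

**Compound list**

1 | syringol (2,6-dimethoxyphenol) | COc1cccc(OC)c1O | starting material
2 | 2-(benzyloxy)-1,3-dimethoxybenzene | COc1cccc(OC)c1OCc1ccccc1 | intermediate
3 | 3-(benzyloxy)-1,5-dibromo-2,4-dimethoxybenzene | COc1c(Br)cc(Br)c(OC)c1OCc1ccccc1 | intermediate
4 | 2,2'-[5-(benzyloxy)-4,6-dimethoxy-1,3-phenylene]bis(4,4,5,5-tetramethyl-1,3,2-dioxaborolane) | COc1c(B2OC(C)(C)C(C)(C)O2)cc(B2OC(C)(C)C(C)(C)O2)c(OC)c1OCc1ccccc1 | intermediate
5 | 5-(benzyloxy)-4,6-dimethoxybenzene-1,3-diol | COc1c(O)cc(O)c(OC)c1OCc1ccccc1 | intermediate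
6 | 3,5-dihydroxy-4-methoxybenzoic acid (4-O-methylgallic acid) | COc1c(O)cc(C(=O)O)cc1O | starting material
7 | benzyl 3,5-bis(benzyloxy)-4-methoxybenzoate | COc1c(OCc2ccccc2)cc(C(=O)OCc2ccccc2)cc1OCc1ccccc1 | intermediate
8 | methyl methoxyacetate | COCC(=O)OC | starting material
9 | methyl 3-[3,5-bis(benzyloxy)-4-methoxyphenyl]-2-methoxy-3-oxopropanoate (racemic) | COC(=O)C(OC)C(=O)c1cc(OCc2ccccc2)c(OC)c(OCc2ccccc2)c1 | intermediate
10 | methyl (E)-3-[3,5-bis(benzyloxy)-4-methoxyphenyl]-2-methoxy-3-{[(trifluoromethyl)sulfonyl]oxy}prop-2-enoate | COC(=O)/C(OC)=C(\OS(=O)(=O)C(F)(F)F)c1cc(OCc2ccccc2)c(OC)c(OCc2ccccc2)c1 | intermediate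
11 | methyl (E)-3-[3-(benzyloxy)-5-hydroxy-2,4-dimethoxyphenoxy]-3-[3,5-bis(benzyloxy)-4-methoxyphenyl]-2-methoxyprop-2-enoate | COC(=O)/C(OC)=C(\Oc1cc(O)c(OC)c(OCc2ccccc2)c1OC)c1cc(OCc2ccccc2)c(OC)c(OCc2ccccc2)c1 | intermediate
12 | methyl (E)-3-[3,5-bis(benzyloxy)-2,4-dimethoxyphenoxy]-3-[3,5-bis(benzyloxy)-4-methoxyphenyl]-2-methoxyprop-2-enoate | COC(=O)/C(OC)=C(\Oc1cc(OCc2ccccc2)c(OC)c(OCc2ccccc2)c1OC)c1cc(OCc2ccccc2)c(OC)c(OCc2ccccc2)c1 | intermediate
13 | (E)-3-[3,5-bis(benzyloxy)-2,4-dimethoxyphenoxy]-3-[3,5-bis(benzyloxy)-4-methoxyphenyl]-2-methoxyprop-2-enoic acid | OC(=O)/C(OC)=C(\Oc1cc(OCc2ccccc2)c(OC)c(OCc2ccccc2)c1OC)c1cc(OCc2ccccc2)c(OC)c(OCc2ccccc2)c1 | intermediate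
14 | (E)-3-[3,5-bis(benzyloxy)-2,4-dimethoxyphenoxy]-3-[3,5-bis(benzyloxy)-4-methoxyphenyl]-2-methoxyprop-2-enoic trifluoroacetic anhydride | O=C(OC(=O)C(F)(F)F)/C(OC)=C(\Oc1cc(OCc2ccccc2)c(OC)c(OCc2ccccc2)c1OC)c1cc(OCc2ccccc2)c(OC)c(OCc2ccccc2)c1 | intermediate
15 | 5,7-bis(benzyloxy)-2-[3,5-bis(benzyloxy)-4-methoxyphenyl]-3,6,8-trimethoxy-4H-chromen-4-one | COc1c(OCc2ccccc2)cc(-c2oc3c(OC)c(OCc4ccccc4)c(OC)c(OCc4ccccc4)c3c(=O)c2OC)cc1OCc1ccccc1 | intermediate
16 | 5,7,3',5'-tetrahydroxy-3,6,8,4'-tetramethoxyflavone | COc1c(O)cc(-c2oc3c(OC)c(O)c(OC)c(O)c3c(=O)c2OC)cc1O | target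

**Step count and risk**

Total steps: 10. Longest linear sequence: 7 steps (steps 4, 5, 6, 7, 8, 9, 10 from 6; equally steps 1, 2, 3, 7, 8, 9, 10 from 1).

Steps most likely to fail:

1. Step 9 (ring closure). Three processes may interfere. Acid-promoted E-to-Z isomerisation of the push–pull alkene before closure would let the acyl group attack C2'/C6' of ring B in a five-membered closure. Acylation at the doubly flanked C4a may be slow. The liberated acid may transfer benzyl groups. The fallback forms the same C4–C4a bond with reversed polarity by a Parham-type anionic cyclisation, which is known chemistry. It sets out from 11, isolated by leaving out the benzylation stage of step 7. NBS (1.0 equiv, CH2Cl2, −40 °C) should brominate the only position ortho to the free phenol and give methyl (E)-3-[3-(benzyloxy)-6-bromo-5-hydroxy-2,4-dimethoxyphenoxy]-3-[3,5-bis(benzyloxy)-4-methoxyphenyl]-2-methoxyprop-2-enoate F1. Benzylation (BnBr, K2CO3, DMF) gives methyl (E)-3-[3,5-bis(benzyloxy)-2-bromo-4,6-dimethoxyphenoxy]-3-[3,5-bis(benzyloxy)-4-methoxyphenyl]-2-methoxyprop-2-enoate F2. Bromine–lithium exchange (n-BuLi, 1.05 equiv, THF, −100 °C) then generates the aryllithium at the future C4a, which should add to the cis methyl ester and expel methoxide. The fallback comes back to the route at 15, bypassing steps 8 and 9.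

2. Step 7 (aryl vinyl ether formation). The phenoxide may attack sulfur and not C3, which transfers the triflyl group and regenerates the β-keto ester enolate. Addition at the tetrasubstituted, α-alkoxy-substituted C3 may be sluggish. The diol may be vinylated twice, and the geometry may partly erode. The fallback replaces addition–elimination by a palladium-catalysed C–O cross-coupling with a phenol that has a single free OH. It sets out from 5, which is monobenzylated (BnBr, 1.0 equiv, K2CO3, acetone; statistical, with recycling of 5) to 3,5-bis(benzyloxy)-2,4-dimethoxyphenol F3. Coupling of F3 with 10 (Pd2(dba)3, tBuXPhos, K3PO4, toluene, 80 °C) proceeds by oxidative addition into the C–OTf bond with retention and C–O reductive elimination. It comes back to the route at 12.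

3. Step 5 (crossed Claisen condensation). The glycolate enolate may self-condense on warming before the rather unreactive benzoate is acylated, or conversion may stay incomplete. The fallback uses an acyl chloride, which acylates the enolate at −78 °C. It sets out from 7, which is saponified (LiOH, THF/MeOH/H2O) to 3,5-bis(benzyloxy)-4-methoxybenzoic acid F4. Oxalyl chloride with catalytic DMF in CH2Cl2 gives 3,5-bis(benzyloxy)-4-methoxybenzoyl chloride F5. F5 is added to the preformed lithium enolate of 8 (2.2 equiv, THF, −78 °C) for C-acylation, and the fallback comes back to the route at 9.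

Further compounds
F1 | step 9 | methyl (E)-3-[3-(benzyloxy)-6-bromo-5-hydroxy-2,4-dimethoxyphenoxy]-3-[3,5-bis(benzyloxy)-4-methoxyphenyl]-2-methoxyprop-2-enoate | COC(=O)/C(OC)=C(\Oc1c(Br)c(O)c(OC)c(OCc2ccccc2)c1OC)c1cc(OCc2ccccc2)c(OC)c(OCc2ccccc2)c1
F2 | step 9 | methyl (E)-3-[3,5-bis(benzyloxy)-2-bromo-4,6-dimethoxyphenoxy]-3-[3,5-bis(benzyloxy)-4-methoxyphenyl]-2-methoxyprop-2-enoate | COC(=O)/C(OC)=C(\Oc1c(Br)c(OCc2ccccc2)c(OC)c(OCc2ccccc2)c1OC)c1cc(OCc2ccccc2)c(OC)c(OCc2ccccc2)c1
F3 | step 7 | 3,5-bis(benzyloxy)-2,4-dimethoxyphenol | COc1c(O)cc(OCc2ccccc2)c(OC)c1OCc1ccccc1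
F4 | step 5 | 3,5-bis(benzyloxy)-4-methoxybenzoic acid | COc1c(OCc2ccccc2)cc(C(=O)O)cc1OCc1ccccc1
F5 | step 5 | 3,5-bis(benzyloxy)-4-methoxybenzoyl chloride | COc1c(OCc2ccccc2)cc(C(=O)Cl)cc1OCc1ccccc1
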